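Readings and results stem from a simulated flask for an exercise.

The amber run held twice the solid reagent of the violet flask, yet its substrate fell no faster, averaging 0.0180 h⁻¹ of the charge up to its reading at 4.00 h against 0.0207 h⁻¹ in the violet flask up to 10.0 h. So I took the rate to follow what stands dissolved of the solid reagent, not the amount of solid.

| flask | substrate | solid reagent | temperature | remark | time |
|---|---|---|---|---|---|
| violet | 0.32 M | 0.32 M | 20 °C | the very flask that is asked about, followed so far |  |
| amber | 0.32 M | 0.64 M | 20 °C | run made earlier |  |
| flask | 0.32 M | 0.320 M | 20 °C |  | 3.0 d |

- violet (time / h: target / %, substrate / %): 10.0: 11.3, 79.3; 20.0: 14.2, 60.3; 30.0: 13.7, 47.0; 40.0: 12.2, 39.2; 50.0: 9.6, 36.3; 60.0: 8.7, 34.0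
- amber (time / h: target / %, substrate / %): 0.333: 0.2, 99.9; 0.500: 0.8, 99.5; 0.833: 0.4, 99.4; 1.33: 1.2, 98.1; 2.50: 3.1, 96.7; 4.00: 5.2, 92.8

(standard deviation of a reading: 0.3 percentage points)

- alpha: change nothing and wait 6.0 d more
- beta: at 3.0 d take out 90 % of the target then present, then wait 6.0 d
- theta: at 3.0 d raise the temperature by 20 K, then wait 6.0 d
- eta: at 3.0 d add substrate, 50.0 % of the amount charged, then wait 6.0 d

- as a solid, counted per litre of solution: solid reagent
- what is taken out of target is counted as made
- the earlier runs were read with a standard deviation of 0.3 percentage points
- at the start none of the solid reagent is in solution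
- additions bring no volume worth counting
- a reading of substrate is of its free form alone

- target, in percent of the substrate first charged, at 3.0 d
- which option adds most target ("none" when 2 percentage points or less is all one gets) (alpha / beta / theta / eta / none)
- target present, with what was taken out counted in, in percent of the substrate first charged, after beta
- target present, with what was taken out counted in, in percent of the substrate first charged, after eta

Late in the violet flask target and substrate were sinking together, so I read their quotient, the standing ratio of target to free substrate, an apparent equilibrium constant, as 0.256 at 60.0 h. I carried the last step of substrate on unchanged to 3.0 d, which gave 31.2 % of the charge, and the ratio then gave 7.99 % of target.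

The weak link was that single ratio, resting on a small reading, so I reforged it with the reading at 50.0 h, which gave 0.264. The mean, 0.260, gave 8.13 %, and that was my number.

If target is in balance with substrate, what is taken out should grow back. For beta I removed 90 % of the target and shared the remaining pool by the ratio, which gave 13.9 % counted in, a gain of 5.8 percentage points, so I chose beta. I put no number on eta, since neither run so far had substrate added.

The forecast differed: 6.3 % (4.5 % to 8 %), best none, beta 6.6 %, eta 1 %, on the ground that “The reagent's useful capacity therefore looks spent, and no fresh target is being made.”

The violet flask gave 8.18 %, best beta with 6 points, beta 14.2 %, eta 9.06 %.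

    substrate + partner ⇌ target (K = 2.30 L mol⁻¹, k = 1.04 L mol⁻¹ h⁻¹, Ea = 62.0 kJ mol⁻¹, ΔH = −31.0 kJ mol⁻¹)
    substrate + partner ⇌ isomer of the product (K = 18.5 L mol⁻¹, k = 0.305 L mol⁻¹ h⁻¹, Ea = 78.0 kJ mol⁻¹, ΔH = −42.0 kJ mol⁻¹)
    solid reagent ⇌ partner, rate k3*(cs3 - [partner]) while solid is left; crystals form when [partner] > cs3 (solubility = 0.190 M, k = 0.0904 h⁻¹)
    (constants at 20 °C)

The violet flask held only 8.18 % because target runs back to substrate and partner: the run without that backward step gives 82.3 %. Set on the simulated amounts of the violet flask at 72.0 h, the ratio of 0.256 that I had read puts beta at 14.3 %. Where the step to target stands at balance, the ratio is K1 times partner, which in the violet flask at 72.0 h comes to 0.244. In the neighbour charged with 1.3 M of substrate, partner stood at 0.0150 M at 72.0 h, and the ratio stood at 0.0345.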